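The earlier runs and the new flask were generated by integration from invented constants, and the scatter is random.

- Target after 80 min was what I had to reckon, in Wednesday's flask against Friday's.

in all of them: starting material 20 mM; free catalyst 0.3 mol%; added ligand 41 µM
- birch: coupling partner 2.3 equiv; temperature 58 °C; run made earlier
- cedar: coupling partner 2.3 equiv; temperature 74 °C; run made earlier
- Wednesday's: coupling partner 4.00 equiv; at 50 °C until 25 min, from then on at 80 °C; time 80 min
- Friday's: coupling partner 6.00 equiv; at 50 °C throughout; time 80 min

| run | time / min | target / % | starting material / % |
|---|---|---|---|
| birch | 3.00 | 2.6 | 97.6 |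
| birch | 6.00 | 5.0 | 95.4 |
| birch | 12.0 | 9.1 | 90.3 |
| birch | 20.0 | 15.4 | 84.2 |
| birch | 40.0 | 26.9 | 71.6 |
| cedar | 1.00 | 1.9 | 97.5 |
| cedar | 2.00 | 3.5 | 95.7 |
| cedar | 4.00 | 7.5 | 91.2 |
| cedar | 6.00 | 10.9 | 88.3 |
| cedar | 12.0 | 20.7 | 79.9 |

(readings scatter by 0.5 percentage points)

- the winner by amount of target, in percent of the starting material charged; "neither" if no more than 2 percentage points parts them (Wednesday's / Friday's / neither)
- how much target is there at the end, in percent of the starting material charged: Wednesday's
- how much target is there at the end, in percent of the starting material charged: Friday's

- the numbers in the tables scatter with a standard deviation of 0.5 percentage points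

- I kept the books on the starting material, the limiting reagent by charge, and booked what reacted as target: at the last readings the two summed to 98.5% of the charge in the birch run and 101% in the cedar run.
- The last target readings gave a rate constant of 0.00783 /min in the birch run and 0.0193 /min in the cedar run, so the constant doubled every 12.3 K, a reading that carries their scatter.
- Both runs held 2.3 equiv of coupling partner, so they showed no order in it, and I carried the constants with that doubling span, taking no account of the charge of coupling partner: 0.00499 /min at 50 °C and 0.0271 /min at 80 °C.
- In my books for Wednesday's flask the cold stretch scored 0.125 and booked 11.7% of the starting material as target, and the hot stretch scored 1.49 and booked 68.4%, so the cold stretch was a correction, smaller than the hot stretch.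
- Added, these make 1.62, my clock sum, each stretch's rate constant times its minutes; the starting material left is the exponential of minus that sum.
- So my books for Wednesday's closed at 80.1% target and 19.9% starting material left.
- Friday's flask, with a clock sum of 0.399, closed at 32.9% target and 67.1% left.
- The forecast named Wednesday's the winner, with 86% for Wednesday's and 61% for Friday's, holding that “The hot stretch outweighs Friday's extra partner”; my winner was the same, but my figure for Friday's was lower than its figure, and my figure for Wednesday's was lower than its figure too.
- Wednesday's gave 67.6% and Friday's 34.6%, so Wednesday's won.

    coupling partner + free catalyst → catalyst intermediate A (k = 21000 /M/h, Ea = 41.0 kJ/mol)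
    starting material + catalyst intermediate A ⇌ catalyst intermediate B (K = 6.70 /M, k = 40000 /M/h, Ea = 52.0 kJ/mol, ΔH = −28.0 kJ/mol)
    catalyst intermediate B → free catalyst + target (k = 1200 /h, Ea = 81.0 kJ/mol)
    2 coupling partner → self-condensation product (k = 14.0 /M/h, Ea = 52.0 kJ/mol)
    free catalyst + added ligand ⇌ idle complex (K = 1.70 × 10⁵ /M, k = 9600 /M/h, Ea = 61.0 kJ/mol, ΔH = 7.00 kJ/mol)
    (constants at 50 °C)

- Read back from its target, Wednesday's flask ended on a clock sum of 1.13, less than my 1.62. The gap between the two flasks came mainly from the temperature programme: Friday's flask without that difference from Wednesday's gave 69.5% instead of 34.6%. For the neighbour of Wednesday's charged with a quarter of the free catalyst, I scaled the read-back sum by that ratio to 0.282, which books 24.6% target; that neighbour gave 21.3%.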